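**Strategy.** The route rests on the local mirror symmetry of the 2,6-dimethoxycyclohexa-2,5-dienone ring: the plane through the spiro carbon C1' and the carbonyl carbon C4' makes C1' non-stereogenic and the two C2'H=C3'(OMe) bonds equivalent. Both are therefore disconnected by aldol logic. In one operation a geminal dialdehyde on C5 of the benzo[7]annulene condenses twice with 1,3-dimethoxyacetone; the second, ring-closing aldol forms a C(OMe)=CH bond and completes the spirodienone. The precursor is a benzosuberane carrying the finished benzoate/dimethyl stereotriad and a C(CHO)2 group, built from an arylmalonate, a trans-dimethylbutyrolactone-derived iodo ester and a Friedel–Crafts ring closure.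

Key step: step 13

Assumption: (S)-4-methyldihydrofuran-2(3H)-one (1) and 1,3-dimethoxypropan-2-one (19) are treated as catalogue compounds; benzo[7]annulene locants are C5 = quaternary (later spiro) carbon, C6 = CH2, C7 and C8 = methyl-bearing carbons, C9 = benzylic oxygenated carbon.

**Step 1**
Reactants: 1 (S)-4-methyldihydrofuran-2(3H)-one
Product: 2 (3S,4S)-3,4-dimethyldihydrofuran-2(3H)-one
Conditions: LDA, THF, −78 °C; then MeI, −78 → −40 °C
Reagents that add atoms: iodomethane, CI
Why: Enolate alkylation of a β-substituted γ-butyrolactone, in which iodomethane should approach the planar lithium enolate anti to the C4 methyl group and so set C3 trans to C4 (substrate control).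

**Step 2**
Reactants: 2 (3S,4S)-3,4-dimethyldihydrofuran-2(3H)-one
Product: 5 methyl (2S,3S)-4-iodo-2,3-dimethylbutanoate, via silyl ester 3 (not isolated), via iodo acid 4 (not isolated)
Conditions: TMSI, CHCl3, 60 °C; then MeOH, 20 °C
Reagents that add atoms: iodotrimethylsilane, C[Si](C)(C)I; methanol, CO
Why: Lactone opening by SN2 attack of iodide at the primary O–CH2 carbon of the O-silylated lactone gives 3, methanolysis frees acid 4, and hydrogen iodide from excess TMSI catalyses its Fischer esterification, neither stereocentre being involved.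

**Step 3**
Reactants: 6 1-bromo-2,3,4-trimethoxybenzene; 7 diethyl malonate
Product: 8 diethyl 2-(2,3,4-trimethoxyphenyl)malonate
Conditions: Pd(OAc)2 (cat.), P(t-Bu)3·HBF4 (cat.), K3PO4, toluene, 80 °C
Reagents that add atoms: none
Why: Palladium-catalysed α-arylation of a malonate (oxidative addition of the aryl bromide to zerovalent palladium bearing the bulky phosphine, enolate exchange, reductive elimination), in which the acidic product stays deprotonated and should not be arylated twice.

**Step 4**
Reactants: 8 diethyl 2-(2,3,4-trimethoxyphenyl)malonate; 5 methyl (2S,3S)-4-iodo-2,3-dimethylbutanoate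
Product: 9 diethyl 2-[(2R,3S)-4-methoxy-2,3-dimethyl-4-oxobutyl]-2-(2,3,4-trimethoxyphenyl)malonate
Conditions: NaH (0.95 equiv), DMF, 0 °C; then 5, 70 °C
Reagents that add atoms: none
Why: SN2 alkylation of the stabilised tertiary malonate anion by the primary iodide creates the quaternary benzylic carbon, and the sub-stoichiometric base leaves nothing able to enolise the methyl ester, so both stereocentres of 5 are carried over (descriptor change at the former C3 is a priority effect only).

**Step 5**
Reactants: 9 diethyl 2-[(2R,3S)-4-methoxy-2,3-dimethyl-4-oxobutyl]-2-(2,3,4-trimethoxyphenyl)malonate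
Product: 10 (2S,3R)-5,5-bis(ethoxycarbonyl)-2,3-dimethyl-5-(2,3,4-trimethoxyphenyl)pentanoic acid
Conditions: Me3SnOH, 1,2-dichloroethane, 80 °C; then 1 M HCl
Reagents that add atoms: trimethyltin hydroxide, C[Sn](C)(C)O
Why: Trimethyltin hydroxide ester hydrolysis should cleave only the methyl ester, because the two ethyl esters sit on a fully substituted aryl-bearing carbon, and its near-neutral conditions should not epimerise the α-stereocentre.

**Step 6**
Reactants: 10 (2S,3R)-5,5-bis(ethoxycarbonyl)-2,3-dimethyl-5-(2,3,4-trimethoxyphenyl)pentanoic acid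
Product: 12 diethyl (7R,8S)-2,3,4-trimethoxy-7,8-dimethyl-9-oxo-6,7,8,9-tetrahydro-5H-benzo[7]annulene-5,5-dicarboxylate, via mixed anhydride 11 (not isolated)
Conditions: TFAA, TFA, CH2Cl2 (high dilution), 0 → 20 °C
Reagents that add atoms: none
Why: Intramolecular Friedel–Crafts acylation through the mixed trifluoroacetic anhydride, in which the tether can reach only the arene carbon para to the central methoxy group, so the seven-membered aryl ketone should form regioselectively; any equilibration α to the new ketone is expected to favour the trans-dimethyl arrangement already present.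

**Step 7**
Reactants: 12 diethyl (7R,8S)-2,3,4-trimethoxy-7,8-dimethyl-9-oxo-6,7,8,9-tetrahydro-5H-benzo[7]annulene-5,5-dicarboxylate
Product: 13 diethyl (7R,8S,9R)-9-hydroxy-2,3,4-trimethoxy-7,8-dimethyl-6,7,8,9-tetrahydro-5H-benzo[7]annulene-5,5-dicarboxylate
Conditions: (S)-2-methyl-CBS-oxazaborolidine (0.2 equiv), BH3·SMe2, THF, −20 → 0 °C
Reagents that add atoms: none
Why: Corey–Bakshi–Shibata reduction, in which the ketone binds the catalyst with its aryl group as the large substituent and hydride is delivered to the Si face of C9, which by analogy with aryl alkyl ketones should give the 9R carbinol trans to the C8 methyl group (reagent control), the esters being inert to borane at this temperature.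

**Step 8**
Reactants: 13 diethyl (7R,8S,9R)-9-hydroxy-2,3,4-trimethoxy-7,8-dimethyl-6,7,8,9-tetrahydro-5H-benzo[7]annulene-5,5-dicarboxylate
Product: 14 [(7R,8S,9R)-9-hydroxy-2,3,4-trimethoxy-7,8-dimethyl-6,7,8,9-tetrahydro-5H-benzo[7]annulene-5,5-diyl]dimethanol
Conditions: LiAlH4, THF, 0 °C → reflux; Fieser work-up
Reagents that add atoms: none
Why: Hydride reduction of both hindered esters to the neopentyl 1,3-diol, which touches no stereocentre and should not hydrogenolyse the benzylic alkoxide; any bridged lactone formed from 13 would converge on the same triol.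

**Step 9**
Reactants: 14 [(7R,8S,9R)-9-hydroxy-2,3,4-trimethoxy-7,8-dimethyl-6,7,8,9-tetrahydro-5H-benzo[7]annulene-5,5-diyl]dimethanol
Product: 15 (7R,8S,9R)-2,3,4-trimethoxy-2',2',7,8-tetramethyl-6,7,8,9-tetrahydrospiro[benzo[7]annulene-5,5'-[1,3]dioxan]-9-ol
Conditions: 2,2-dimethoxypropane, PPTS (cat.), CH2Cl2, 20 °C
Reagents that add atoms: 2,2-dimethoxypropane, COC(C)(C)OC
Why: Acid-catalysed transketalisation, in which only the 2,2-disubstituted propane-1,3-diol can form an unstrained six-membered 1,3-dioxane, so the benzylic C9 hydroxyl should stay free.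

**Step 10**
Reactants: 15 (7R,8S,9R)-2,3,4-trimethoxy-2',2',7,8-tetramethyl-6,7,8,9-tetrahydrospiro[benzo[7]annulene-5,5'-[1,3]dioxan]-9-ol
Product: 16 (7R,8S,9R)-2,3,4-trimethoxy-2',2',7,8-tetramethyl-6,7,8,9-tetrahydrospiro[benzo[7]annulene-5,5'-[1,3]dioxan]-9-yl benzoate
Conditions: BzCl, pyridine, DMAP (cat.), CH2Cl2, 0 → 40 °C
Reagents that add atoms: benzoyl chloride, O=C(Cl)c1ccccc1
Why: DMAP-catalysed acylation (nucleophilic catalysis through the N-benzoylpyridinium ion) of the only free hydroxyl group, with retention at C9.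

**Step 11**
Reactants: 16 (7R,8S,9R)-2,3,4-trimethoxy-2',2',7,8-tetramethyl-6,7,8,9-tetrahydrospiro[benzo[7]annulene-5,5'-[1,3]dioxan]-9-yl benzoate
Product: 17 (7R,8S,9R)-5,5-bis(hydroxymethyl)-2,3,4-trimethoxy-7,8-dimethyl-6,7,8,9-tetrahydro-5H-benzo[7]annulen-9-yl benzoate
Conditions: AcOH/H2O/THF (4:1:1), 40 °C
Reagents that add atoms: none
Why: Mild acid hydrolysis of the isopropylidene ketal, to which the benzoate and the aryl methyl ethers should be stable and under which acyl migration would need an eight-membered transition state.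

**Step 12**
Reactants: 17 (7R,8S,9R)-5,5-bis(hydroxymethyl)-2,3,4-trimethoxy-7,8-dimethyl-6,7,8,9-tetrahydro-5H-benzo[7]annulen-9-yl benzoate
Product: 18 (7R,8S,9R)-5,5-diformyl-2,3,4-trimethoxy-7,8-dimethyl-6,7,8,9-tetrahydro-5H-benzo[7]annulen-9-yl benzoate
Conditions: Dess–Martin periodinane, NaHCO3, CH2Cl2, 0 → 20 °C; used crude
Reagents that add atoms: none
Why: Dess–Martin oxidation of both primary neopentyl alcohols under buffered, non-basic conditions, which should avoid retro-aldol loss of formaldehyde at the β-hydroxy aldehyde stage and leave the benzoate untouched.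

**Step 13**
Reactants: 18 (7R,8S,9R)-5,5-diformyl-2,3,4-trimethoxy-7,8-dimethyl-6,7,8,9-tetrahydro-5H-benzo[7]annulen-9-yl benzoate; 19 1,3-dimethoxypropan-2-one
Product: 22 (7R,8S,9R)-2,3,3',4,5'-pentamethoxy-7,8-dimethyl-4'-oxo-6,7,8,9-tetrahydrospiro[benzo[7]annulene-5,1'-cyclohexa[2,5]dien]-9-yl benzoate, via open-chain aldol 20 (not isolated), via cyclic diol 21 (not isolated)
Conditions: 19 (2 equiv), pyrrolidine (0.3 equiv), AcOH (0.3 equiv), 4 Å molecular sieves, toluene, 20 → 60 °C
Reagents that add atoms: none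
Why: The pyrrolidine enamine of 19 adds to one formyl group of 18 (crossed aldol addition) to give 20, a second enamine at the remaining CH2OMe carbon attacks the other formyl group and closes the six-membered ring by forming the C(OMe)–CH bond (21), and twofold E1cB dehydration, driven by the cross-conjugated dienone, gives 22. The closest known reaction type is the aldol ring closure of a Robinson annulation onto an α-quaternary aldehyde, doubled as in the condensation of dialdehydes with 1,3-disubstituted acetones to cyclic dienones. The ring closes in the 6-(enolexo)-exo-trig mode. No stereocentre is created in the product: the carbinol and C(OMe) centres of 20 and 21 are erased on dehydration and C1' becomes non-stereogenic, so it is irrelevant which of the two diastereotopic formyl groups reacts first. The step needs aldehyde-over-benzoate chemoselectivity and suppression of retro-Claisen deformylation of the non-enolisable malonaldehyde, which buffered amine catalysis without hydroxide or alkoxide should secure; regiochemistry is fixed because the already substituted α-carbon of 20 could only close a four-membered ring. An open-chain E-enone formed by premature dehydration should be returned to the productive path by reversible conjugate addition of pyrrolidine.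

**Compound list**

1 | (S)-4-methyldihydrofuran-2(3H)-one | C[C@@H]1COC(=O)C1 | starting material
2 | (3S,4S)-3,4-dimethyldihydrofuran-2(3H)-one | C[C@@H]1COC(=O)[C@H]1C | intermediate
3 | trimethylsilyl (2S,3S)-4-iodo-2,3-dimethylbutanoate | C[Si](C)(C)OC(=O)[C@@H](C)[C@H](C)CI | intermediate
4 | (2S,3S)-4-iodo-2,3-dimethylbutanoic acid | OC(=O)[C@@H](C)[C@H](C)CI | intermediate
5 | methyl (2S,3S)-4-iodo-2,3-dimethylbutanoate | COC(=O)[C@@H](C)[C@H](C)CI | intermediate
6 | 1-bromo-2,3,4-trimethoxybenzene | COc1ccc(Br)c(OC)c1OC | starting material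
7 | diethyl malonate | CCOC(=O)CC(=O)OCC | starting material
8 | diethyl 2-(2,3,4-trimethoxyphenyl)malonate | CCOC(=O)C(C(=O)OCC)c1ccc(OC)c(OC)c1OC | intermediate
9 | diethyl 2-[(2R,3S)-4-methoxy-2,3-dimethyl-4-oxobutyl]-2-(2,3,4-trimethoxyphenyl)malonate | CCOC(=O)C(C[C@@H](C)[C@H](C)C(=O)OC)(C(=O)OCC)c1ccc(OC)c(OC)c1OC | intermediate
10 | (2S,3R)-5,5-bis(ethoxycarbonyl)-2,3-dimethyl-5-(2,3,4-trimethoxyphenyl)pentanoic acid | CCOC(=O)C(C[C@@H](C)[C@H](C)C(=O)O)(C(=O)OCC)c1ccc(OC)c(OC)c1OC | intermediate
11 | mixed anhydride of 10 with trifluoroacetic acid | CCOC(=O)C(C[C@@H](C)[C@H](C)C(=O)OC(=O)C(F)(F)F)(C(=O)OCC)c1ccc(OC)c(OC)c1OC | intermediate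
12 | diethyl (7R,8S)-2,3,4-trimethoxy-7,8-dimethyl-9-oxo-6,7,8,9-tetrahydro-5H-benzo[7]annulene-5,5-dicarboxylate | CCOC(=O)C1(C(=O)OCC)C[C@@H](C)[C@H](C)C(=O)c2cc(OC)c(OC)c(OC)c21 | intermediate
13 | diethyl (7R,8S,9R)-9-hydroxy-2,3,4-trimethoxy-7,8-dimethyl-6,7,8,9-tetrahydro-5H-benzo[7]annulene-5,5-dicarboxylate | CCOC(=O)C1(C(=O)OCC)C[C@@H](C)[C@H](C)[C@@H](O)c2cc(OC)c(OC)c(OC)c21 | intermediate
14 | [(7R,8S,9R)-9-hydroxy-2,3,4-trimethoxy-7,8-dimethyl-6,7,8,9-tetrahydro-5H-benzo[7]annulene-5,5-diyl]dimethanol | OCC1(CO)C[C@@H](C)[C@H](C)[C@@H](O)c2cc(OC)c(OC)c(OC)c21 | intermediate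
15 | (7R,8S,9R)-2,3,4-trimethoxy-2',2',7,8-tetramethyl-6,7,8,9-tetrahydrospiro[benzo[7]annulene-5,5'-[1,3]dioxan]-9-ol | CC1(C)OCC2(CO1)C[C@@H](C)[C@H](C)[C@@H](O)c1cc(OC)c(OC)c(OC)c12 | intermediate
16 | (7R,8S,9R)-2,3,4-trimethoxy-2',2',7,8-tetramethyl-6,7,8,9-tetrahydrospiro[benzo[7]annulene-5,5'-[1,3]dioxan]-9-yl benzoate | CC1(C)OCC2(CO1)C[C@@H](C)[C@H](C)[C@@H](OC(=O)c1ccccc1)c1cc(OC)c(OC)c(OC)c12 | intermediate
17 | (7R,8S,9R)-5,5-bis(hydroxymethyl)-2,3,4-trimethoxy-7,8-dimethyl-6,7,8,9-tetrahydro-5H-benzo[7]annulen-9-yl benzoate | OCC1(CO)C[C@@H](C)[C@H](C)[C@@H](OC(=O)c2ccccc2)c2cc(OC)c(OC)c(OC)c21 | intermediate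
18 | (7R,8S,9R)-5,5-diformyl-2,3,4-trimethoxy-7,8-dimethyl-6,7,8,9-tetrahydro-5H-benzo[7]annulen-9-yl benzoate | O=CC1(C=O)C[C@@H](C)[C@H](C)[C@@H](OC(=O)c2ccccc2)c2cc(OC)c(OC)c(OC)c21 | intermediate
19 | 1,3-dimethoxypropan-2-one | COCC(=O)COC | starting material
20 | (7R,8S,9R)-5-formyl-5-(1-hydroxy-2,4-dimethoxy-3-oxobutyl)-2,3,4-trimethoxy-7,8-dimethyl-6,7,8,9-tetrahydro-5H-benzo[7]annulen-9-yl benzoate (open-chain aldol, mixture at the new centres) | COCC(=O)C(OC)C(O)C1(C=O)C[C@@H](C)[C@H](C)[C@@H](OC(=O)c2ccccc2)c2cc(OC)c(OC)c(OC)c21 | intermediate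
21 | (7R,8S,9R)-2',6'-dihydroxy-2,3,3',4,5'-pentamethoxy-7,8-dimethyl-4'-oxo-6,7,8,9-tetrahydrospiro[benzo[7]annulene-5,1'-cyclohexan]-9-yl benzoate (cyclic diol, mixture at the new centres) | COC1C(O)C2(C(O)C(OC)C1=O)C[C@@H](C)[C@H](C)[C@@H](OC(=O)c1ccccc1)c1cc(OC)c(OC)c(OC)c12 | intermediate
22 | (7R,8S,9R)-2,3,3',4,5'-pentamethoxy-7,8-dimethyl-4'-oxo-6,7,8,9-tetrahydrospiro[benzo[7]annulene-5,1'-cyclohexa[2,5]dien]-9-yl benzoate | COC1=CC2(C=C(OC)C1=O)C[C@@H](C)[C@H](C)[C@@H](OC(=O)c1ccccc1)c1cc(OC)c(OC)c(OC)c12 | target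

**Step count.** Total: 13 steps. Longest linear sequence: 12 steps (1 → 2 → 5 → 9 → 10 → 12 → 13 → 14 → 15 → 16 → 17 → 18 → 22, that is steps 1, 2 and 4–13); step 3 is a one-step branch.

**Steps most likely to fail**

1. Step 13. Retro-Claisen loss of a formyl group from the non-enolisable malonaldehyde, or stalling at an open-chain enone of the wrong geometry, may outrun ring closure. The fallback sets out from 18 and returns at 22; it separates kinetic addition from elimination. The preformed lithium enolate of 19 (LDA, THF, −78 °C) is added to 18 to give open-chain aldol 20. Soft enolisation (MgBr2·OEt2, i-Pr2NEt, CH2Cl2, 0 °C) closes it to cyclic diol 21. Mesylation (MsCl, Et3N, CH2Cl2, 0 °C) gives the bis(methanesulfonate) of the cyclic diol F1, and DBU-induced twofold E1cB elimination then gives 22.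

2. Step 7. Facial selectivity may be poor or reversed, because the twisted, ortho-substituted aryl group may not behave as the large substituent and the bias of the C8 methyl group may oppose the catalyst. The fallback sets out from 12 and returns at 16; it sets C9 by inversion instead of by hydride face selection. A bulky hydride (LiBH(s-Bu)3, THF, −78 °C) should attack anti to the C8 methyl group and give diethyl (7R,8S,9S)-9-hydroxy-2,3,4-trimethoxy-7,8-dimethyl-6,7,8,9-tetrahydro-5H-benzo[7]annulene-5,5-dicarboxylate F2. LiAlH4 reduction gives the (9S)-triol F3 and 2,2-dimethoxypropane/PPTS the (9S)-acetonide alcohol F4. A Mitsunobu reaction with benzoic acid (PPh3, DIAD, toluene, 0 → 20 °C) then installs the benzoate with inversion to give 16.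

3. Step 4. Substitution may be slow, because the hindered tertiary arylmalonate anion meets a β-branched iodide, so elimination of hydrogen iodide and decomposition can compete. The fallback sets out from 5 and 7 and returns at 9; it makes the quaternary centre by aryl transfer instead of alkylation. The unhindered sodium enolate of 7 is alkylated with 5 (NaH, DMF, 50 °C) to diethyl 2-[(2R,3S)-4-methoxy-2,3-dimethyl-4-oxobutyl]malonate F5. (2,3,4-Trimethoxyphenyl)lead triacetate F6 is prepared from commercial (2,3,4-trimethoxyphenyl)boronic acid with Pb(OAc)4 and catalytic Hg(OAc)2 in CHCl3. It arylates the sodium enolate of F5 in pyridine/CHCl3 at 40 °C (Pinhey arylation) to give 9.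

**Further compounds**

F1 | step 13 | (7R,8S,9R)-2,3,3',4,5'-pentamethoxy-7,8-dimethyl-2',6'-bis(methylsulfonyloxy)-4'-oxo-6,7,8,9-tetrahydrospiro[benzo[7]annulene-5,1'-cyclohexan]-9-yl benzoate | COC1C(OS(C)(=O)=O)C2(C(OS(C)(=O)=O)C(OC)C1=O)C[C@@H](C)[C@H](C)[C@@H](OC(=O)c1ccccc1)c1cc(OC)c(OC)c(OC)c12
F2 | step 7 | diethyl (7R,8S,9S)-9-hydroxy-2,3,4-trimethoxy-7,8-dimethyl-6,7,8,9-tetrahydro-5H-benzo[7]annulene-5,5-dicarboxylate | CCOC(=O)C1(C(=O)OCC)C[C@@H](C)[C@H](C)[C@H](O)c2cc(OC)c(OC)c(OC)c21
F3 | step 7 | [(7R,8S,9S)-9-hydroxy-2,3,4-trimethoxy-7,8-dimethyl-6,7,8,9-tetrahydro-5H-benzo[7]annulene-5,5-diyl]dimethanol | OCC1(CO)C[C@@H](C)[C@H](C)[C@H](O)c2cc(OC)c(OC)c(OC)c21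
F4 | step 7 | (7R,8S,9S)-2,3,4-trimethoxy-2',2',7,8-tetramethyl-6,7,8,9-tetrahydrospiro[benzo[7]annulene-5,5'-[1,3]dioxan]-9-ol | CC1(C)OCC2(CO1)C[C@@H](C)[C@H](C)[C@H](O)c1cc(OC)c(OC)c(OC)c12
F5 | step 4 | diethyl 2-[(2R,3S)-4-methoxy-2,3-dimethyl-4-oxobutyl]malonate | CCOC(=O)C(C[C@@H](C)[C@H](C)C(=O)OC)C(=O)OCC
F6 | step 4 | (2,3,4-trimethoxyphenyl)lead triacetate | COc1ccc([Pb](OC(C)=O)(OC(C)=O)OC(C)=O)c(OC)c1OC
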